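Cedar and elm are two earlier runs with the same substrate charge and different partner charges, and the flask takes more partner than either.

| flask | substrate | partner | remark | time |
|---|---|---|---|---|
| cedar | 0.14 M | 0.10 M | run made earlier |  |
| elm | 0.14 M | 0.16 M | run made earlier |  |
| flask | 0.14 M | 0.210 M |  | 12 d |

- cedar (time / d: target / %, substrate / %): 0.125: 2.7, 58.4; 0.250: 6.9, 32.8; 0.625: 9.7, 5.1; 1.25: 5.4, 1.2; 3.00: 0, 0; 8.00: 0, 0.8
- elm (time / d: target / %, substrate / %): 0.125: 3.6, 55.7; 0.250: 10.1, 35.2; 0.625: 14.3, 8.0; 1.25: 5.2, 0; 3.00: 2.8, 0; 8.00: 0, 0.2

(each reading ± 1 percentage point)

1. the best time, 12 d at the latest, for target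
2. the amount of target, in percent of the substrate charged, at that time



When does target stand highest? At 8.00 d it reads 0% in cedar and 0% in elm, and the highest reading of each run stands at 0.625 d. So I look for an early maximum near that time, not at the limit of 12 d.

How high does it go? From cedar to elm, partner rises 1.60-fold and the highest reading 1.47-fold. The logarithm of the second ratio over that of the first is the apparent order of the peak in partner, n = 0.826. It puts one mean slope in place of the whole curve of peak against partner. Scaling the elm reading by the partner ratio to the power n, I get 17.9% for the flask.

What does that mean cost? With n at 1, a plain proportional rise, my reckoning for the flask gives 18.8%, which is 0.90 percentage points higher, against a scatter of 1 point.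

The forecast, holding that “Target rises with partner, but less than proportionally”, gives 18% (14.5% to 22.5%) at 0.5 d (0.3 d to 0.75 d).

The flask gives 17.6% at 0.459 d.

    substrate → open intermediate (k = 5.14 × 10⁻⁵ /s)
    partner ⇌ dormant form (K = 0.410, k = 0.00107 /s)
    partner → second intermediate (k = 7.38 × 10⁻⁵ /s)
    open intermediate + second intermediate ⇌ target (K = 4.82 /M, k = 4.56 × 10⁻⁴ /M/s)
    target → over-reaction product (k = 5.77 × 10⁻⁵ /s)

The flask stands 0.30 points below my figure, and both answers lie inside the forecast's ranges. The neighbour flask keeps the recipe but takes 0.084 M of partner, which is less than cedar's charge. Scaling the cedar reading down with the same n gives 8.40%, and that neighbour flask's best is 9.02%.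

The data were generated by integration on assumed constants; noise was put on by code.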